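In a closed, stirred vessel the gas Z dissolves as D, J turns Q and D reversibly into E, and Q and D also leak irreversibly to Q.D.

    Z ⇌ D, rate k1*(csat - [D]) (k1 = 0.019 s⁻¹, csat = 7.1 mM)
    Q + D + J ⇌ J + E (K2 = 280 M⁻¹, k2 = 52000 M⁻² s⁻¹)
    J → G (k3 = 4.1 × 10⁻⁶ s⁻¹)
    Q + D → Q.D (k4 = 0.12 M⁻¹ s⁻¹)

Q 0.070 M; Z 7.1 mM (held); J 0.2 mol%; time 40 min

- at the start none of D is dissolved
- run time (flask): 40 min

1. the E standing at 40 min, as a percentage of the Q charged
2. the change that raises the amount of E at 40 min, in percent of the Q charged most ("none" if none brings more than 2 percentage points) (autumn / winter / noon / none)
3. amount of E at 40 min, in percent of the Q charged, after noon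

- autumn: doubling the transfer coefficient of step 1, all else as stated
- winter: doubling the amount of J, all else as stated
- noon: doubling the saturation concentration of Z, all else as stated

With [D] at saturation, the catalysed equilibrium gives [E]/[Q] = 1.99, so in this flask E holds 66.5% of the pool [Q] + [E]. That pool then decays, pseudo-first-order, at 0.0171 min⁻¹, the drain constant: the leak's rate constant times saturation [D] times the part of the pool that is free Q. I treated the equilibrium as settled because it relaxes at 4.66 min⁻¹. Transfer at its full rate needs 5.75 min to supply E's share, so I started the drain then and committed to 37.0%. The same reckoning gave 37.7% for noon and 35.3% for autumn, while winter changes neither share, drain nor delay, so I expected no gain above 2 percentage points.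

The forecast gave 36%, none and 35% after noon, saying that “the slow side reaction to Q.D steadily drains the Q+E pool”; its figure for the flask lies below mine, and so does its noon figure.

The flask gave 36.2%, best change none, and 37.0% after noon. Its pool stood at 76.5% at 20.0 min and 54.7% at 40.0 min, where the drain constant carries the first reading to 54.3%. For the same flask read at 1.0 h, the drain constant gives 26.3% E, and that flask held 25.9%.

The constants are those of an exercise; no experiment stands behind them.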